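(The earlier runs and the new flask were computed for substances that don't exist; noise was put on by code.)

A leftover from the runs below: the south-east run reads 8.2% monomer in chains at 6.00 min, where north reads 11.8% and north-west 11.6%, and it differs from them in two charges at once, with initiator halved and protic impurity lowest.

the same everywhere: free monomer 0.10 M
- north: protic impurity 2.8 mM; initiator 4.2 mol%; run made earlier
- north-west: protic impurity 4.4 mM; initiator 4.2 mol%; run made earlier
- south-east: protic impurity 2 mM; initiator 2.1 mol%; run made earlier
- flask: protic impurity 2.00 mM; initiator 4.2 mol%; time 25 min

| run | time / min | monomer in chains / % | free monomer / % |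
|---|---|---|---|
| north | 1.50 | 6.4 | 75.5 |
| north | 2.50 | 7.8 | 63.4 |
| north | 4.00 | 10.5 | 52.7 |
| north | 6.00 | 11.8 | 41.3 |
| north | 10.0 | 10.4 | 27.1 |
| north | 15.0 | 8.1 | 17.8 |
| north | 25.0 | 4.0 | 9.4 |
| north-west | 1.50 | 6.6 | 73.0 |
| north-west | 2.50 | 8.8 | 62.0 |
| north-west | 4.00 | 10.2 | 50.8 |
| north-west | 6.00 | 11.6 | 39.9 |
| north-west | 10.0 | 10.3 | 26.6 |
| north-west | 15.0 | 7.7 | 18.8 |
| north-west | 25.0 | 4.2 | 9.6 |
| south-east | 1.50 | 4.5 | 76.2 |
| south-east | 3.00 | 7.1 | 63.1 |
| south-east | 6.00 | 8.2 | 43.8 |
| south-east | 12.0 | 7.5 | 27.4 |
| south-east | 25.0 | 3.8 | 12.3 |

(readings scatter by 0.5 percentage points)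

- when, up to 25 min, the flask holds most monomer in chains
- the amount of monomer in chains, in percent of the free monomer charged, at that time



Two chemists split that leftover differently. The first holds to the initiator: she takes the peak to grow as the square root of the loading. She carries the chain yield per root of loading, the peak monomer in chains as a fraction of the charge divided by the square root of the initiator loading: 0.571, from the north and north-west peaks. On the south-east loading it gives 8.27% against the 8.2% read there. The flask shares the north loading, so she expects 11.7%, near 6.00 min.

The second holds to the impurity. North and north-west agree, he says, but both lie at or above 2.8 mM, and the one run at 2 mM is low. The flask has that same impurity, so he expects about 8.2%. The two expectations stand 3.5 percentage points apart, with a scatter of 0.5 points, so one flask can separate them.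

The forecast takes the first side, calling the south-east fall “roughly the square root of the initiator ratio”: 11.8% at 6.2 min, a little above her figure.

The flask gives 11.6% at 6.52 min, more than the second chemist's number.

    initiator → 2 initiating radical (k = 5.80 × 10⁻⁴ /s)
    protic impurity + free monomer → quenched substrate (k = 1.70 /M/s)
    monomer in chains → over-reaction product (k = 0.00290 /s)
    2 growing radical → dead chain (k = 4.00 × 10⁸ /M/s)
    free monomer + growing radical → monomer in chains + growing radical, rate k5*[growing radical]*[free monomer] (k = 11000 /M/s)
    2 free monomer → homo dimer (k = 0.0120 /M/s)
    free monomer + initiating radical → growing radical + monomer in chains (k = 2.30 × 10⁵ /M/s)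

The flask's own yield per root of loading is 0.568, against the carried 0.571. The second chemist keeps the early free-monomer count: by 2.50 min the flask's protic impurity stands at 0% and quenched substrate at 2.00%. On a neighbour flask charged with 17 mol% initiator, the carried yield gives 23.5%, and that neighbour reaches 22.1%. At 25.0 min it holds 0% of its free monomer, the limiting reagent there, and 4.42% monomer in chains.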